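## Retrosynthetic overview

- The target comes from its penta-O-benzyl, bis-O-(benzyloxy)methyl ether by one neutral hydrogenolysis. The 12-membered diolide is the only ring made in the route; ring A (one aromatic C–H) and ring B (fully substituted) both derive from one purchased arene.
- The diolide is closed by Mitsunobu macrolactonization, which inverts C2 of the ring B half to R. The first ester is made by intermolecular Mitsunobu esterification of the ring B acid with the ring A alcohol, which inverts C2 of the ring A half to R.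
- The ring A alcohol and ring B acid come from a (1S,2S) and a (1R,2S) aryl carbinol. Ortho-bromination and bromine–lithium exchange install the carboxyl groups and the extra oxygen of ring B.
- Both carbinols come from one aryl iodide and one (S)-lactaldehyde silyl ether. The anti carbinol is made by Felkin–Anh aryltitanium addition; the syn carbinol is made by a new catalyst-controlled nickel/chromium arylation (the key new step).
- The aryl iodide comes from 2-methoxyresorcinol by sterically controlled C–H borylation, benzylation and iododeboronation.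

Assumption: the (S)-lactaldehyde tert-butyldimethylsilyl ether is bought; otherwise it is two steps from ethyl (S)-lactate (TBSCl, then DIBAL-H).

## Route

Step 1
Reactants: 1 2-methoxybenzene-1,3-diol
Product: 4 2-methoxy-5-(4,4,5,5-tetramethyl-1,3,2-dioxaborolan-2-yl)benzene-1,3-diol, via bis(O-boryl) ether 2 (not isolated), via C5-borylated bis(O-boryl) ether 3 (not isolated)
Conditions: HBpin (3.6 equiv), [Ir(OMe)(cod)]2 (1.5 mol %), 4,4′-di-tert-butyl-2,2′-bipyridine (3 mol %), THF, rt then 80 °C; then MeOH, rt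
Reagents that add atoms: pinacolborane, CC1(C)OBOC1(C)C
Why: Iridium-catalysed C–H borylation after in-flask O-borylation of both phenols; boron goes to C5, the only ring C–H without an ortho substituent, and methanol removes the O-boryl groups.

Step 2
Reactants: 4 2-methoxy-5-(4,4,5,5-tetramethyl-1,3,2-dioxaborolan-2-yl)benzene-1,3-diol
Product: 5 2-[3,5-bis(benzyloxy)-4-methoxyphenyl]-4,4,5,5-tetramethyl-1,3,2-dioxaborolane
Conditions: BnBr (2.3 equiv), K2CO3, DMF, rt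
Reagents that add atoms: benzyl bromide, BrCc1ccccc1
Why: Williamson ether synthesis on both phenols; the pinacol boronate tolerates carbonate in DMF at room temperature.

Step 3
Reactants: 5 2-[3,5-bis(benzyloxy)-4-methoxyphenyl]-4,4,5,5-tetramethyl-1,3,2-dioxaborolane
Product: 6 1,3-bis(benzyloxy)-5-iodo-2-methoxybenzene
Conditions: CuI (10 mol %), 1,10-phenanthroline (20 mol %), KI (1.5 equiv), MeOH/H2O 4:1, air, 80 °C
Reagents that add atoms: potassium iodide, [K+].[I-]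
Why: Copper-catalysed oxidative iododeboronation replaces boron by iodine at the same carbon, so the regiochemistry of step 1 is kept.

Step 4
Reactants: 6 1,3-bis(benzyloxy)-5-iodo-2-methoxybenzene; 7 (S)-2-[(tert-butyldimethylsilyl)oxy]propanal
Product: 9 (1S,2S)-1-[3,5-bis(benzyloxy)-4-methoxyphenyl]-2-[(tert-butyldimethylsilyl)oxy]propan-1-ol, via O-trimethylsilyl ether 8 (not isolated)
Conditions: CrCl2 (10 mol %), chiral oxazoline–sulfonamide ligand L (12 mol %, the enantiomer that gives the Si-face adduct), Et3N (25 mol %), NiCl2(dme) (2 mol %), Mn, TMSCl, MeCN, rt; then aqueous citric acid, THF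
Reagents that add atoms: none
Why: Proposed new method: a catalyst-controlled anti-Felkin (1,2-syn) arylation in the Nozaki–Hiyama–Kishi manifold, in which zerovalent nickel inserts into the C–I bond of 6, the aryl group passes to chromium, and the ligand-bound aryl–chromium species adds to the Si face of 7 through a closed non-chelated transition state where the ligand rather than the weakly biasing α-OTBS centre selects the face, setting C1 as S; Mn turns the chromium over, TMSCl releases it as silyl ether 8, which is cleaved on work-up; the closest known reaction type is the catalytic asymmetric nickel/chromium addition of alkenyl halides to aldehydes with catalyst-controlled diastereoselection.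

Step 5
Reactants: 9 (1S,2S)-1-[3,5-bis(benzyloxy)-4-methoxyphenyl]-2-[(tert-butyldimethylsilyl)oxy]propan-1-ol
Product: 10 (1S,2S)-1-[(benzyloxy)methoxy]-1-[3,5-bis(benzyloxy)-4-methoxyphenyl]-2-[(tert-butyldimethylsilyl)oxy]propane
Conditions: BOMCl, i-Pr2NEt, Bu4NI (cat.), CH2Cl2, 40 °C
Reagents that add atoms: benzyl chloromethyl ether, ClCOCc1ccccc1
Why: O-alkylation with an α-chloro ether under amine base (BOM protection); no alkoxide forms, so the neighbouring silyl group does not migrate.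

Step 6
Reactants: 10 (1S,2S)-1-[(benzyloxy)methoxy]-1-[3,5-bis(benzyloxy)-4-methoxyphenyl]-2-[(tert-butyldimethylsilyl)oxy]propane
Product: 11 (1S,2S)-1-[(benzyloxy)methoxy]-1-[3,5-bis(benzyloxy)-2-bromo-4-methoxyphenyl]-2-[(tert-butyldimethylsilyl)oxy]propane
Conditions: NBS (1.02 equiv), MeCN, 0 °C
Reagents that add atoms: N-bromosuccinimide, O=C1CCC(=O)N1Br
Why: Electrophilic aromatic bromination at one of the two equivalent positions ortho to the side chain and para to a benzyloxy group; one equivalent at 0 °C stops at the monobromide.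

Step 7
Reactants: 11 (1S,2S)-1-[(benzyloxy)methoxy]-1-[3,5-bis(benzyloxy)-2-bromo-4-methoxyphenyl]-2-[(tert-butyldimethylsilyl)oxy]propane
Product: 13 allyl 2,4-bis(benzyloxy)-6-{(1S,2S)-1-[(benzyloxy)methoxy]-2-[(tert-butyldimethylsilyl)oxy]propyl}-3-methoxybenzoate, via aryllithium 12 (not isolated)
Conditions: n-BuLi (1.05 equiv), THF, −78 °C; then cannulated into allyl chloroformate (3 equiv), THF, −78 °C
Reagents that add atoms: allyl chloroformate, C=CCOC(=O)Cl
Why: Bromine–lithium exchange followed by acylation of the aryllithium with a chloroformate; the di-ortho-substituted ester formed is too hindered for a second addition.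

Step 8
Reactants: 13 allyl 2,4-bis(benzyloxy)-6-{(1S,2S)-1-[(benzyloxy)methoxy]-2-[(tert-butyldimethylsilyl)oxy]propyl}-3-methoxybenzoate
Product: 14 allyl 2,4-bis(benzyloxy)-6-{(1S,2S)-1-[(benzyloxy)methoxy]-2-hydroxypropyl}-3-methoxybenzoate
Conditions: HF·pyridine, pyridine, THF, 0 °C to rt; used at once
Reagents that add atoms: none
Why: Fluoride desilylation under mildly acidic conditions; no alkoxide is formed, so the hydroxy ester does not close to the six-membered lactone.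

Step 9
Reactants: 6 1,3-bis(benzyloxy)-5-iodo-2-methoxybenzene; 7 (S)-2-[(tert-butyldimethylsilyl)oxy]propanal
Product: 17 (1R,2S)-1-[3,5-bis(benzyloxy)-4-methoxyphenyl]-2-[(tert-butyldimethylsilyl)oxy]propan-1-ol, via aryllithium 15 (not isolated), via aryltitanium triisopropoxide 16 (not isolated)
Conditions: n-BuLi (1.05 equiv), THF, −78 °C; ClTi(OiPr)3, −78 to −40 °C; then 7, −78 to −20 °C; aqueous NH4Cl
Reagents that add atoms: none
Why: Iodine–lithium exchange, transmetallation and Felkin–Anh addition of the non-chelating aryltitanium reagent (OTBS anti to the incoming aryl) give the 1,2-anti carbinol with C1 as R (about 9:1, minor isomer removed by chromatography).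

Step 10
Reactants: 17 (1R,2S)-1-[3,5-bis(benzyloxy)-4-methoxyphenyl]-2-[(tert-butyldimethylsilyl)oxy]propan-1-ol
Product: 18 (1R,2S)-1-[(benzyloxy)methoxy]-1-[3,5-bis(benzyloxy)-4-methoxyphenyl]-2-[(tert-butyldimethylsilyl)oxy]propane
Conditions: BOMCl, i-Pr2NEt, Bu4NI (cat.), CH2Cl2, 40 °C
Reagents that add atoms: benzyl chloromethyl ether, ClCOCc1ccccc1
Why: BOM protection by O-alkylation with an α-chloro ether under amine base, as in step 5.

Step 11
Reactants: 18 (1R,2S)-1-[(benzyloxy)methoxy]-1-[3,5-bis(benzyloxy)-4-methoxyphenyl]-2-[(tert-butyldimethylsilyl)oxy]propane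
Product: 19 (1R,2S)-1-[(benzyloxy)methoxy]-1-[3,5-bis(benzyloxy)-2-bromo-4-methoxyphenyl]-2-[(tert-butyldimethylsilyl)oxy]propane
Conditions: NBS (1.02 equiv), MeCN, 0 °C
Reagents that add atoms: N-bromosuccinimide, O=C1CCC(=O)N1Br
Why: Electrophilic aromatic monobromination ortho to the side chain, as in step 6.

Step 12
Reactants: 19 (1R,2S)-1-[(benzyloxy)methoxy]-1-[3,5-bis(benzyloxy)-2-bromo-4-methoxyphenyl]-2-[(tert-butyldimethylsilyl)oxy]propane
Product: 22 2,4-bis(benzyloxy)-6-{(1R,2S)-1-[(benzyloxy)methoxy]-2-[(tert-butyldimethylsilyl)oxy]propyl}-3-methoxyphenol, via aryllithium 20 (not isolated), via dimethyl arylboronate 21 (not isolated)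
Conditions: n-BuLi (1.05 equiv), THF, −78 °C; B(OMe)3, −78 °C to rt; then AcOH, 30% H2O2, 0 °C to rt
Reagents that add atoms: hydrogen peroxide, OO
Why: Bromine–lithium exchange, borylation and peroxide oxidation of the arylboronate turn the C–Br bond into the C–OH bond that distinguishes ring B.

Step 13
Reactants: 22 2,4-bis(benzyloxy)-6-{(1R,2S)-1-[(benzyloxy)methoxy]-2-[(tert-butyldimethylsilyl)oxy]propyl}-3-methoxyphenol
Product: 23 (1R,2S)-1-[(benzyloxy)methoxy]-2-[(tert-butyldimethylsilyl)oxy]-1-[2,3,5-tris(benzyloxy)-4-methoxyphenyl]propane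
Conditions: BnBr, K2CO3, DMF, 50 °C
Reagents that add atoms: benzyl bromide, BrCc1ccccc1
Why: Williamson ether synthesis on the new phenol; the secondary silyl ether is stable to carbonate.

Step 14
Reactants: 23 (1R,2S)-1-[(benzyloxy)methoxy]-2-[(tert-butyldimethylsilyl)oxy]-1-[2,3,5-tris(benzyloxy)-4-methoxyphenyl]propane
Product: 24 (1R,2S)-1-[(benzyloxy)methoxy]-2-[(tert-butyldimethylsilyl)oxy]-1-[2,3,5-tris(benzyloxy)-6-bromo-4-methoxyphenyl]propane
Conditions: NBS (1.05 equiv), MeCN, 0 °C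
Reagents that add atoms: N-bromosuccinimide, O=C1CCC(=O)N1Br
Why: Electrophilic aromatic bromination at the only C–H left on the tetra-alkoxy ring, so the regiochemistry is unambiguous.

Step 15
Reactants: 24 (1R,2S)-1-[(benzyloxy)methoxy]-2-[(tert-butyldimethylsilyl)oxy]-1-[2,3,5-tris(benzyloxy)-6-bromo-4-methoxyphenyl]propane
Product: 26 2,4,5-tris(benzyloxy)-6-{(1R,2S)-1-[(benzyloxy)methoxy]-2-[(tert-butyldimethylsilyl)oxy]propyl}-3-methoxybenzoic acid, via aryllithium 25 (not isolated)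
Conditions: n-BuLi (1.05 equiv), THF, −78 °C; CO2, −78 °C to rt; then 1 M HCl to pH 3
Reagents that add atoms: carbon dioxide, O=C=O
Why: Bromine–lithium exchange and carboxylation of the aryllithium give the hindered benzoic acid directly.

Step 16
Reactants: 26 2,4,5-tris(benzyloxy)-6-{(1R,2S)-1-[(benzyloxy)methoxy]-2-[(tert-butyldimethylsilyl)oxy]propyl}-3-methoxybenzoic acid; 14 allyl 2,4-bis(benzyloxy)-6-{(1S,2S)-1-[(benzyloxy)methoxy]-2-hydroxypropyl}-3-methoxybenzoate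
Product: 27 allyl 2,4-bis(benzyloxy)-6-{(1S,2R)-1-[(benzyloxy)methoxy]-2-[(2,4,5-tris(benzyloxy)-6-{(1R,2S)-1-[(benzyloxy)methoxy]-2-[(tert-butyldimethylsilyl)oxy]propyl}-3-methoxybenzoyl)oxy]propyl}-3-methoxybenzoate
Conditions: PPh3 (2 equiv), DIAD (2 equiv), toluene, 0.3 M, 0 °C to rt
Reagents that add atoms: none
Why: Mitsunobu esterification, in which the carboxylate is the nucleophile so the di-ortho substitution of the acid does not matter; SN2 inversion turns C2 of the ring A half from S to R.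

Step 17
Reactants: 27 allyl 2,4-bis(benzyloxy)-6-{(1S,2R)-1-[(benzyloxy)methoxy]-2-[(2,4,5-tris(benzyloxy)-6-{(1R,2S)-1-[(benzyloxy)methoxy]-2-[(tert-butyldimethylsilyl)oxy]propyl}-3-methoxybenzoyl)oxy]propyl}-3-methoxybenzoate
Product: 28 2,4-bis(benzyloxy)-6-{(1S,2R)-1-[(benzyloxy)methoxy]-2-[(2,4,5-tris(benzyloxy)-6-{(1R,2S)-1-[(benzyloxy)methoxy]-2-[(tert-butyldimethylsilyl)oxy]propyl}-3-methoxybenzoyl)oxy]propyl}-3-methoxybenzoic acid
Conditions: Pd(PPh3)4 (5 mol %), morpholine (5 equiv), THF, rt; dilute citric acid work-up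
Reagents that add atoms: none
Why: Palladium-catalysed allyl transfer to morpholine (Tsuji–Trost deallylation) frees the acid under neutral conditions that leave the aryl esters, silyl ether and acetals untouched.

Step 18
Reactants: 28 2,4-bis(benzyloxy)-6-{(1S,2R)-1-[(benzyloxy)methoxy]-2-[(2,4,5-tris(benzyloxy)-6-{(1R,2S)-1-[(benzyloxy)methoxy]-2-[(tert-butyldimethylsilyl)oxy]propyl}-3-methoxybenzoyl)oxy]propyl}-3-methoxybenzoic acid
Product: 29 2,4-bis(benzyloxy)-6-{(1S,2R)-1-[(benzyloxy)methoxy]-2-[(2,4,5-tris(benzyloxy)-6-{(1R,2S)-1-[(benzyloxy)methoxy]-2-hydroxypropyl}-3-methoxybenzoyl)oxy]propyl}-3-methoxybenzoic acid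
Conditions: HF·pyridine, pyridine, THF, 0 °C to rt; used at once
Reagents that add atoms: none
Why: Fluoride desilylation without alkoxide formation, so the freed hydroxyl does not attack the neighbouring hindered ester.

Step 19
Reactants: 29 2,4-bis(benzyloxy)-6-{(1S,2R)-1-[(benzyloxy)methoxy]-2-[(2,4,5-tris(benzyloxy)-6-{(1R,2S)-1-[(benzyloxy)methoxy]-2-hydroxypropyl}-3-methoxybenzoyl)oxy]propyl}-3-methoxybenzoic acid
Product: 30 penta-O-benzyl bis-O-[(benzyloxy)methyl] derivative of the target macrodiolide (2R and 1S in the ring A half; 2R and 1R in the ring B half)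
Conditions: PPh3 (5 equiv), DIAD (5 equiv), toluene, 0.002 M, slow addition of 29 over 8 h, rt
Reagents that add atoms: none
Why: Mitsunobu macrolactonization at high dilution closes the 12-membered diolide; SN2 attack of the ring A carboxylate inverts C2 of the ring B half from S to R.

Step 20
Reactants: 30 penta-O-benzyl bis-O-[(benzyloxy)methyl] derivative of the target macrodiolide
Product: 32 target macrodiolide CNP0086623.1, via bis(hemiformal) 31 (not isolated)
Conditions: H2 (1 atm), 10% Pd/C, EtOAc/EtOH 1:1, rt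
Reagents that add atoms: none
Why: Hydrogenolysis cleaves all seven O-benzyl bonds; the two O–CH2OH hemiformals left from the BOM groups lose formaldehyde, and the neutral conditions avoid acyl migration or phthalide formation at the free benzylic hydroxyls.

## Compound list

1 | 2-methoxybenzene-1,3-diol | COc1c(O)cccc1O | starting material
2 | 2-methoxy-1,3-bis[(4,4,5,5-tetramethyl-1,3,2-dioxaborolan-2-yl)oxy]benzene | COc1c(OB2OC(C)(C)C(C)(C)O2)cccc1OB1OC(C)(C)C(C)(C)O1 | intermediate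
3 | 2-{4-methoxy-3,5-bis[(4,4,5,5-tetramethyl-1,3,2-dioxaborolan-2-yl)oxy]phenyl}-4,4,5,5-tetramethyl-1,3,2-dioxaborolane | COc1c(OB2OC(C)(C)C(C)(C)O2)cc(B2OC(C)(C)C(C)(C)O2)cc1OB1OC(C)(C)C(C)(C)O1 | intermediate
4 | 2-methoxy-5-(4,4,5,5-tetramethyl-1,3,2-dioxaborolan-2-yl)benzene-1,3-diol | COc1c(O)cc(B2OC(C)(C)C(C)(C)O2)cc1O | intermediate
5 | 2-[3,5-bis(benzyloxy)-4-methoxyphenyl]-4,4,5,5-tetramethyl-1,3,2-dioxaborolane | COc1c(OCc2ccccc2)cc(B2OC(C)(C)C(C)(C)O2)cc1OCc1ccccc1 | intermediate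
6 | 1,3-bis(benzyloxy)-5-iodo-2-methoxybenzene | COc1c(OCc2ccccc2)cc(I)cc1OCc1ccccc1 | intermediate
7 | (S)-2-[(tert-butyldimethylsilyl)oxy]propanal | C[C@H](O[Si](C)(C)C(C)(C)C)C=O | starting material
8 | (1S,2S)-1-[3,5-bis(benzyloxy)-4-methoxyphenyl]-2-[(tert-butyldimethylsilyl)oxy]-1-[(trimethylsilyl)oxy]propane | C[C@H](O[Si](C)(C)C(C)(C)C)[C@@H](O[Si](C)(C)C)c1cc(OCc2ccccc2)c(OC)c(OCc2ccccc2)c1 | intermediate
9 | (1S,2S)-1-[3,5-bis(benzyloxy)-4-methoxyphenyl]-2-[(tert-butyldimethylsilyl)oxy]propan-1-ol | C[C@H](O[Si](C)(C)C(C)(C)C)[C@@H](O)c1cc(OCc2ccccc2)c(OC)c(OCc2ccccc2)c1 | intermediate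
10 | (1S,2S)-1-[(benzyloxy)methoxy]-1-[3,5-bis(benzyloxy)-4-methoxyphenyl]-2-[(tert-butyldimethylsilyl)oxy]propane | C[C@H](O[Si](C)(C)C(C)(C)C)[C@@H](OCOCc1ccccc1)c1cc(OCc2ccccc2)c(OC)c(OCc2ccccc2)c1 | intermediate
11 | (1S,2S)-1-[(benzyloxy)methoxy]-1-[3,5-bis(benzyloxy)-2-bromo-4-methoxyphenyl]-2-[(tert-butyldimethylsilyl)oxy]propane | C[C@H](O[Si](C)(C)C(C)(C)C)[C@@H](OCOCc1ccccc1)c1cc(OCc2ccccc2)c(OC)c(OCc2ccccc2)c1Br | intermediate
12 | aryllithium from 11 (lithium in place of bromine) | C[C@H](O[Si](C)(C)C(C)(C)C)[C@@H](OCOCc1ccccc1)c1cc(OCc2ccccc2)c(OC)c(OCc2ccccc2)c1[Li] | intermediate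
13 | allyl 2,4-bis(benzyloxy)-6-{(1S,2S)-1-[(benzyloxy)methoxy]-2-[(tert-butyldimethylsilyl)oxy]propyl}-3-methoxybenzoate | C[C@H](O[Si](C)(C)C(C)(C)C)[C@@H](OCOCc1ccccc1)c1cc(OCc2ccccc2)c(OC)c(OCc2ccccc2)c1C(=O)OCC=C | intermediate
14 | allyl 2,4-bis(benzyloxy)-6-{(1S,2S)-1-[(benzyloxy)methoxy]-2-hydroxypropyl}-3-methoxybenzoate | C[C@H](O)[C@@H](OCOCc1ccccc1)c1cc(OCc2ccccc2)c(OC)c(OCc2ccccc2)c1C(=O)OCC=C | intermediate
15 | [3,5-bis(benzyloxy)-4-methoxyphenyl]lithium | [Li]c1cc(OCc2ccccc2)c(OC)c(OCc2ccccc2)c1 | intermediate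
16 | [3,5-bis(benzyloxy)-4-methoxyphenyl]titanium triisopropoxide | CC(C)O[Ti](OC(C)C)(OC(C)C)c1cc(OCc2ccccc2)c(OC)c(OCc2ccccc2)c1 | intermediate
17 | (1R,2S)-1-[3,5-bis(benzyloxy)-4-methoxyphenyl]-2-[(tert-butyldimethylsilyl)oxy]propan-1-ol | C[C@H](O[Si](C)(C)C(C)(C)C)[C@H](O)c1cc(OCc2ccccc2)c(OC)c(OCc2ccccc2)c1 | intermediate
18 | (1R,2S)-1-[(benzyloxy)methoxy]-1-[3,5-bis(benzyloxy)-4-methoxyphenyl]-2-[(tert-butyldimethylsilyl)oxy]propane | C[C@H](O[Si](C)(C)C(C)(C)C)[C@H](OCOCc1ccccc1)c1cc(OCc2ccccc2)c(OC)c(OCc2ccccc2)c1 | intermediate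
19 | (1R,2S)-1-[(benzyloxy)methoxy]-1-[3,5-bis(benzyloxy)-2-bromo-4-methoxyphenyl]-2-[(tert-butyldimethylsilyl)oxy]propane | C[C@H](O[Si](C)(C)C(C)(C)C)[C@H](OCOCc1ccccc1)c1c(Br)c(OCc2ccccc2)c(OC)c(OCc2ccccc2)c1 | intermediate
20 | aryllithium from 19 (lithium in place of bromine) | C[C@H](O[Si](C)(C)C(C)(C)C)[C@H](OCOCc1ccccc1)c1c([Li])c(OCc2ccccc2)c(OC)c(OCc2ccccc2)c1 | intermediate
21 | dimethyl arylboronate from 20 (B(OMe)2 in place of lithium) | C[C@H](O[Si](C)(C)C(C)(C)C)[C@H](OCOCc1ccccc1)c1c(B(OC)OC)c(OCc2ccccc2)c(OC)c(OCc2ccccc2)c1 | intermediate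
22 | 2,4-bis(benzyloxy)-6-{(1R,2S)-1-[(benzyloxy)methoxy]-2-[(tert-butyldimethylsilyl)oxy]propyl}-3-methoxyphenol | C[C@H](O[Si](C)(C)C(C)(C)C)[C@H](OCOCc1ccccc1)c1c(O)c(OCc2ccccc2)c(OC)c(OCc2ccccc2)c1 | intermediate
23 | (1R,2S)-1-[(benzyloxy)methoxy]-2-[(tert-butyldimethylsilyl)oxy]-1-[2,3,5-tris(benzyloxy)-4-methoxyphenyl]propane | C[C@H](O[Si](C)(C)C(C)(C)C)[C@H](OCOCc1ccccc1)c1c(OCc2ccccc2)c(OCc2ccccc2)c(OC)c(OCc2ccccc2)c1 | intermediate
24 | (1R,2S)-1-[(benzyloxy)methoxy]-2-[(tert-butyldimethylsilyl)oxy]-1-[2,3,5-tris(benzyloxy)-6-bromo-4-methoxyphenyl]propane | C[C@H](O[Si](C)(C)C(C)(C)C)[C@H](OCOCc1ccccc1)c1c(OCc2ccccc2)c(OCc2ccccc2)c(OC)c(OCc2ccccc2)c1Br | intermediate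
25 | aryllithium from 24 (lithium in place of bromine) | C[C@H](O[Si](C)(C)C(C)(C)C)[C@H](OCOCc1ccccc1)c1c(OCc2ccccc2)c(OCc2ccccc2)c(OC)c(OCc2ccccc2)c1[Li] | intermediate
26 | 2,4,5-tris(benzyloxy)-6-{(1R,2S)-1-[(benzyloxy)methoxy]-2-[(tert-butyldimethylsilyl)oxy]propyl}-3-methoxybenzoic acid | C[C@H](O[Si](C)(C)C(C)(C)C)[C@H](OCOCc1ccccc1)c1c(OCc2ccccc2)c(OCc2ccccc2)c(OC)c(OCc2ccccc2)c1C(=O)O | intermediate
27 | allyl 2,4-bis(benzyloxy)-6-{(1S,2R)-1-[(benzyloxy)methoxy]-2-[(2,4,5-tris(benzyloxy)-6-{(1R,2S)-1-[(benzyloxy)methoxy]-2-[(tert-butyldimethylsilyl)oxy]propyl}-3-methoxybenzoyl)oxy]propyl}-3-methoxybenzoate | C[C@H](O[Si](C)(C)C(C)(C)C)[C@H](OCOCc1ccccc1)c1c(OCc2ccccc2)c(OCc2ccccc2)c(OC)c(OCc2ccccc2)c1C(=O)O[C@H](C)[C@@H](OCOCc1ccccc1)c1cc(OCc2ccccc2)c(OC)c(OCc2ccccc2)c1C(=O)OCC=C | intermediate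
28 | 2,4-bis(benzyloxy)-6-{(1S,2R)-1-[(benzyloxy)methoxy]-2-[(2,4,5-tris(benzyloxy)-6-{(1R,2S)-1-[(benzyloxy)methoxy]-2-[(tert-butyldimethylsilyl)oxy]propyl}-3-methoxybenzoyl)oxy]propyl}-3-methoxybenzoic acid | C[C@H](O[Si](C)(C)C(C)(C)C)[C@H](OCOCc1ccccc1)c1c(OCc2ccccc2)c(OCc2ccccc2)c(OC)c(OCc2ccccc2)c1C(=O)O[C@H](C)[C@@H](OCOCc1ccccc1)c1cc(OCc2ccccc2)c(OC)c(OCc2ccccc2)c1C(=O)O | intermediate
29 | 2,4-bis(benzyloxy)-6-{(1S,2R)-1-[(benzyloxy)methoxy]-2-[(2,4,5-tris(benzyloxy)-6-{(1R,2S)-1-[(benzyloxy)methoxy]-2-hydroxypropyl}-3-methoxybenzoyl)oxy]propyl}-3-methoxybenzoic acid | C[C@H](O)[C@H](OCOCc1ccccc1)c1c(OCc2ccccc2)c(OCc2ccccc2)c(OC)c(OCc2ccccc2)c1C(=O)O[C@H](C)[C@@H](OCOCc1ccccc1)c1cc(OCc2ccccc2)c(OC)c(OCc2ccccc2)c1C(=O)O | intermediate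
30 | target macrodiolide with all five phenols as benzyl ethers and both benzylic hydroxyls as (benzyloxy)methyl ethers | COc1c(OCc3ccccc3)cc2c(c1OCc1ccccc1)C(=O)O[C@H](C)[C@H](OCOCc1ccccc1)c1c(OCc3ccccc3)c(OCc3ccccc3)c(OC)c(OCc3ccccc3)c1C(=O)O[C@H](C)[C@H]2OCOCc1ccccc1 | intermediate
31 | target macrodiolide with both benzylic hydroxyls as hydroxymethyl (hemiformal) ethers | COc1c(O)cc2c(c1O)C(=O)O[C@H](C)[C@H](OCO)c1c(O)c(O)c(OC)c(O)c1C(=O)O[C@H](C)[C@H]2OCO | intermediate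
32 | CNP0086623.1, 12-membered diolide of the ring A and ring B hydroxy acids (2R and 1S in the ring A half; 2R and 1R in the ring B half) | COc1c(O)cc2c(c1O)C(=O)O[C@H](C)[C@H](O)c1c(O)c(O)c(OC)c(O)c1C(=O)O[C@H](C)[C@H]2O | target

## Step count and risk

Total step count: 20. Longest linear sequence: 15 steps (steps 1–3, 9–15, 16–20).

The three steps most likely to fail:

**Step 4 (the proposed new step).** The catalyst may fail to override the Felkin preference of the aldehyde, or aryl transfer from nickel to chromium may be slow and give biaryl. The fallback uses known chemistry, sets out from carbinol 17 (made in step 9) and comes back at 9. Dess–Martin periodinane with NaHCO3 in CH2Cl2 at rt oxidises 17 to the ketone (S)-1-[3,5-bis(benzyloxy)-4-methoxyphenyl]-2-[(tert-butyldimethylsilyl)oxy]propan-1-one F1. LiBH(s-Bu)3 in THF at −78 °C then reduces F1 under Felkin–Anh control, with hydride anti to the silyloxy group, to the syn carbinol 9, which enters step 5.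

**Step 16.** The SN2 step at a β-alkoxy secondary carbinol is slow, and the ortho allyl ester carbonyl of 14 could participate, giving retention or the six-membered lactone. The fallback sets out from 14 and comes back at 27. MsCl and Et3N in CH2Cl2 at 0 °C convert 14 into the mesylate allyl 2,4-bis(benzyloxy)-6-{(1S,2S)-1-[(benzyloxy)methoxy]-2-[(methylsulfonyl)oxy]propyl}-3-methoxybenzoate F2. F2, acid 26 and Cs2CO3 in DMF at 60 °C then give 27 by cesium carboxylate alkylation with inversion.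

**Step 19.** Oligomers, ester participation at the activated carbinol and lactonization of 29 compete with the 12-membered ring closure. The fallback sets out from 27 and comes back at 30:
- HF·pyridine in THF/pyridine removes the silyl group of 27 to give the hydroxy diester allyl 2,4-bis(benzyloxy)-6-{(1S,2R)-1-[(benzyloxy)methoxy]-2-[(2,4,5-tris(benzyloxy)-6-{(1R,2S)-1-[(benzyloxy)methoxy]-2-hydroxypropyl}-3-methoxybenzoyl)oxy]propyl}-3-methoxybenzoate F3.
- MsCl and Et3N in CH2Cl2 at 0 °C give the mesylate allyl 2,4-bis(benzyloxy)-6-{(1S,2R)-1-[(benzyloxy)methoxy]-2-[(2,4,5-tris(benzyloxy)-6-{(1R,2S)-1-[(benzyloxy)methoxy]-2-[(methylsulfonyl)oxy]propyl}-3-methoxybenzoyl)oxy]propyl}-3-methoxybenzoate F4.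
- Pd(PPh3)4 and morpholine in THF at rt remove the allyl group to give the mesylate acid 2,4-bis(benzyloxy)-6-{(1S,2R)-1-[(benzyloxy)methoxy]-2-[(2,4,5-tris(benzyloxy)-6-{(1R,2S)-1-[(benzyloxy)methoxy]-2-[(methylsulfonyl)oxy]propyl}-3-methoxybenzoyl)oxy]propyl}-3-methoxybenzoic acid F5.
- Cs2CO3 in DMF at 0.003 M and 60 °C closes F5 to 30 by intramolecular cesium carboxylate displacement of the mesylate with inversion.

Further compounds
F1 | step 4 | (S)-1-[3,5-bis(benzyloxy)-4-methoxyphenyl]-2-[(tert-butyldimethylsilyl)oxy]propan-1-one | C[C@H](O[Si](C)(C)C(C)(C)C)C(=O)c1cc(OCc2ccccc2)c(OC)c(OCc2ccccc2)c1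
F2 | step 16 | allyl 2,4-bis(benzyloxy)-6-{(1S,2S)-1-[(benzyloxy)methoxy]-2-[(methylsulfonyl)oxy]propyl}-3-methoxybenzoate | C[C@H](OS(C)(=O)=O)[C@@H](OCOCc1ccccc1)c1cc(OCc2ccccc2)c(OC)c(OCc2ccccc2)c1C(=O)OCC=C
F3 | step 19 | allyl 2,4-bis(benzyloxy)-6-{(1S,2R)-1-[(benzyloxy)methoxy]-2-[(2,4,5-tris(benzyloxy)-6-{(1R,2S)-1-[(benzyloxy)methoxy]-2-hydroxypropyl}-3-methoxybenzoyl)oxy]propyl}-3-methoxybenzoate | C[C@H](O)[C@H](OCOCc1ccccc1)c1c(OCc2ccccc2)c(OCc2ccccc2)c(OC)c(OCc2ccccc2)c1C(=O)O[C@H](C)[C@@H](OCOCc1ccccc1)c1cc(OCc2ccccc2)c(OC)c(OCc2ccccc2)c1C(=O)OCC=C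
F4 | step 19 | allyl 2,4-bis(benzyloxy)-6-{(1S,2R)-1-[(benzyloxy)methoxy]-2-[(2,4,5-tris(benzyloxy)-6-{(1R,2S)-1-[(benzyloxy)methoxy]-2-[(methylsulfonyl)oxy]propyl}-3-methoxybenzoyl)oxy]propyl}-3-methoxybenzoate | C[C@H](OS(C)(=O)=O)[C@H](OCOCc1ccccc1)c1c(OCc2ccccc2)c(OCc2ccccc2)c(OC)c(OCc2ccccc2)c1C(=O)O[C@H](C)[C@@H](OCOCc1ccccc1)c1cc(OCc2ccccc2)c(OC)c(OCc2ccccc2)c1C(=O)OCC=C
F5 | step 19 | 2,4-bis(benzyloxy)-6-{(1S,2R)-1-[(benzyloxy)methoxy]-2-[(2,4,5-tris(benzyloxy)-6-{(1R,2S)-1-[(benzyloxy)methoxy]-2-[(methylsulfonyl)oxy]propyl}-3-methoxybenzoyl)oxy]propyl}-3-methoxybenzoic acid | C[C@H](OS(C)(=O)=O)[C@H](OCOCc1ccccc1)c1c(OCc2ccccc2)c(OCc2ccccc2)c(OC)c(OCc2ccccc2)c1C(=O)O[C@H](C)[C@@H](OCOCc1ccccc1)c1cc(OCc2ccccc2)c(OC)c(OCc2ccccc2)c1C(=O)O
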